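**Strategy.** The route rests on disconnecting the C11–C12 bond. C12 is an isolated secondary carbinol between the C11 methylene of the ring B side arm (C9–C11, homoallylic to the exocyclic C8=C17 alkene) and C13 of the butenolide ring. With that ring held at the furan oxidation level, C12 is the carbonyl carbon of a heteroaryl aldehyde. A ligand-controlled, titanium-mediated addition of a C11 alkylzinc reagent therefore joins the two fragments and fixes the 12R centre in one operation, independently of the remote decalin stereocentres. The precursors are the primary C11 iodide of a trans-decalin, assembled by a radical epoxy-polyene bicyclisation, and 2-(trimethylsilyl)furan-3-carbaldehyde.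

Key step: step 9

Remark on numbering and one assumption: labdane numbering is used for all decalin compounds (C11 = CH2 on C9, C17 = exocyclic methylene carbon, C18 = equatorial CH2O group on C4, C19 = axial methyl on C4, C20 = methyl on C10, C13–C16 = furan or butenolide carbons); the Re-face preference of the (1S,2S) ligand in step 9 is assumed by mirror-image analogy with the Si-face preference of its (1R,2R) antipode.

Step 1
Reactants: 1 (2E,6E)-farnesyl acetate
Product: 2 (2E,6E,10E)-12-hydroxyfarnesyl acetate
Conditions: SeO2 (cat.), salicylic acid (cat.), t-BuOOH (70% aq.), CH2Cl2, 0 °C to rt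
Reagents that add atoms: tert-butyl hydroperoxide CC(C)(C)OO (oxygen atom, relayed by catalytic selenium dioxide O=[Se]=O)
Why: SeO2-catalysed allylic oxidation (ene reaction then [2,3]-sigmatropic shift) should attack the most electron-rich, terminal trisubstituted alkene at its E methyl group, the 2,3-alkene being deactivated by the allylic acetate, and so give the (10E) primary allylic alcohol.

Step 2
Reactants: 2 (2E,6E,10E)-12-hydroxyfarnesyl acetate
Product: 3 (10R,11R)-10,11-epoxy-12-hydroxyfarnesyl acetate
Conditions: Ti(OiPr)4 (cat.), D-(−)-diethyl tartrate (cat.), t-BuOOH, 4 Å molecular sieves, CH2Cl2, −20 °C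
Reagents that add atoms: tert-butyl hydroperoxide CC(C)(C)OO
Why: Sharpless asymmetric epoxidation acts only on the allylic alcohol alkene, and with D-(−)-diethyl tartrate the oxygen should be delivered to the face that gives the (10R,11R) oxirane, which fixes the future C3 configuration and keeps CH2OH trans to the chain.

Step 3
Reactants: 3 (10R,11R)-10,11-epoxy-12-hydroxyfarnesyl acetate
Product: 4 (10R,11R)-12-(tert-butyldimethylsilyloxy)-10,11-epoxyfarnesyl acetate
Conditions: TBSCl, imidazole, DMF, 0 °C to rt
Reagents that add atoms: tert-butyldimethylsilyl chloride CC(C)(C)[Si](C)(C)Cl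
Why: Standard silylation masks the primary hydroxyl group, which would otherwise bind titanium in the next step, and makes the CH2OR substituent clearly bulkier than the methyl group on the same carbon.

Step 4
Reactants: 4 (10R,11R)-12-(tert-butyldimethylsilyloxy)-10,11-epoxyfarnesyl acetate
Product: 5 (3R,4S,5S,9R,10R)-18-(tert-butyldimethylsilyloxy)-3-hydroxy-12,13,14,15,16-pentanorlabd-8(17)-en-11-yl acetate
Conditions: Cp2TiCl2, Mn dust, THF, rt (Cp2TiCl formed in situ); aq. NaH2PO4 work-up
Reagents that add atoms: none
Why: Cp2TiCl (trivalent titanium) opens the oxirane homolytically at the tertiary carbon and the β-titanoxy radical closes ring A and then ring B by two 6-endo-trig cyclisations through a chair–chair array (reductive epoxy-polyene radical bicyclisation), with C3 coming from the epoxide, the trans ring fusion (C5, C10) and the equatorial C9 arm from the two E alkenes, the bulkier CH2OTBS group expected in the equatorial position at the planar C4 radical, and the final C8 radical converted by a second Cp2TiCl into the exocyclic C8=C17 alkene.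

Step 5
Reactants: 5 (3R,4S,5S,9R,10R)-18-(tert-butyldimethylsilyloxy)-3-hydroxy-12,13,14,15,16-pentanorlabd-8(17)-en-11-yl acetate
Product: 6 (3R,4S,5S,9R,10R)-18-(tert-butyldimethylsilyloxy)-3-(triethylsilyloxy)-12,13,14,15,16-pentanorlabd-8(17)-en-11-yl acetate
Conditions: TESOTf, 2,6-lutidine, CH2Cl2, −78 to 0 °C
Reagents that add atoms: triethylsilyl trifluoromethanesulfonate CC[Si](CC)(CC)OS(=O)(=O)C(F)(F)F
Why: Silylation of the hindered equatorial secondary alcohol with the reactive silyl triflate protects O3 against the organometallic and hydride reagents that follow.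

Step 6
Reactants: 6 (3R,4S,5S,9R,10R)-18-(tert-butyldimethylsilyloxy)-3-(triethylsilyloxy)-12,13,14,15,16-pentanorlabd-8(17)-en-11-yl acetate
Product: 7 (3R,4S,5S,9R,10R)-18-(tert-butyldimethylsilyloxy)-3-(triethylsilyloxy)-12,13,14,15,16-pentanorlabd-8(17)-en-11-ol
Conditions: K2CO3 (cat.), MeOH, 0 °C to rt
Reagents that add atoms: none
Why: Mild base-catalysed transesterification should remove the primary acetate while both silyl ethers stay in place.

Step 7
Reactants: 7 (3R,4S,5S,9R,10R)-18-(tert-butyldimethylsilyloxy)-3-(triethylsilyloxy)-12,13,14,15,16-pentanorlabd-8(17)-en-11-ol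
Product: 8 (3R,4S,5S,9R,10R)-11-iodo-18-(tert-butyldimethylsilyloxy)-3-(triethylsilyloxy)-12,13,14,15,16-pentanorlabd-8(17)-ene
Conditions: I2, PPh3, imidazole, CH2Cl2, 0 °C to rt
Reagents that add atoms: iodine II
Why: Appel-type iodination converts the only free (primary) alcohol into the iodide by SN2 displacement of the alkoxyphosphonium ion without touching C9 or the exocyclic alkene.

Step 8
Reactants: 9 furan-3-carbaldehyde
Product: 13 2-(trimethylsilyl)furan-3-carbaldehyde, via lithium amino alkoxide 10 (not isolated), via C2-lithiated amino alkoxide 11 (not isolated), via C2-silylated amino alkoxide 12 (not isolated)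
Conditions: Me2NCH2CH2NHMe, n-BuLi, THF, −78 °C; then n-BuLi, −20 °C; then Me3SiCl, −78 °C to rt; aq. HCl work-up
Reagents that add atoms: chlorotrimethylsilane C[Si](C)(C)Cl
Why: Directed ortho-metalation: the lithium amide adds to the aldehyde to give an α-amino alkoxide that protects the formyl group and directs n-BuLi by chelation to the adjacent furan C2, so that silylation and hydrolysis should give the 2-silyl aldehyde.

Step 9
Reactants: 8 (3R,4S,5S,9R,10R)-11-iodo-18-(tert-butyldimethylsilyloxy)-3-(triethylsilyloxy)-12,13,14,15,16-pentanorlabd-8(17)-ene; 13 2-(trimethylsilyl)furan-3-carbaldehyde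
Product: 16 (3R,4S,5S,9R,10S,12R)-15,16-epoxy-18-(tert-butyldimethylsilyloxy)-3-(triethylsilyloxy)-16-(trimethylsilyl)labda-8(17),13(16),14-trien-12-ol, via alkylzinc iodide 14 (not isolated), via silylmethyl alkylzinc 15 (not isolated)
Conditions: Zn dust, LiCl, THF, 40 °C; then Me3SiCH2Li, −78 to 0 °C; then Ti(OiPr)4, (1S,2S)-1,2-bis(trifluoromethanesulfonamido)cyclohexane (8 mol %), 13, Et2O/toluene, −20 °C; aq. NH4Cl
Reagents that add atoms: none
Why: Zinc inserts into the C11–I bond to give the primary alkylzinc iodide 14, and Me3SiCH2Li converts it into the mixed diorganozinc 15, whose silylmethyl group is a non-transferable dummy; Ti(OiPr)4 and the C2-symmetric bis(triflamide) form a chiral titanium bis(sulfonamido) Lewis acid that binds aldehyde 13, accepts the alkyl group from zinc and delivers it to the carbonyl carbon, forging C11–C12. The closest known reaction type is the catalytic enantioselective addition of dialkylzinc and mixed alkyl(silylmethyl)zinc reagents to aromatic aldehydes under Ti(OiPr)4/1,2-bis(sulfonamido)cyclohexane catalysis. No ring is closed. The only new stereocentre, C12, is set by the ligand: the (1S,2S) antipode should direct the alkyl group to the Re face of the formyl group and give 12R, while C9, one methylene away, is too remote to compete and stays untouched because C11 is a saturated homoallylic (not allylic) centre that cannot transpose across C8=C17. The step needs selective transfer of the decalin alkyl over the silylmethyl group (secured by the α-silyl dummy ligand), 1,2-addition instead of β-hydride reduction of the aldehyde by the β-branched zinc reagent (secured by titanium mediation at −20 °C) and Re-face selectivity (secured by the ligand, with the planar heteroaryl ring acting as the large substituent).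

Step 10
Reactants: 16 (3R,4S,5S,9R,10S,12R)-15,16-epoxy-18-(tert-butyldimethylsilyloxy)-3-(triethylsilyloxy)-16-(trimethylsilyl)labda-8(17),13(16),14-trien-12-ol
Product: 18 (3R,4S,5S,9R,10S,12R)-12-hydroxy-18-(tert-butyldimethylsilyloxy)-3-(triethylsilyloxy)labda-8(17),13-dien-16,15-olide, via hydroxybutenolide 17 (not isolated)
Conditions: O2, hν (visible light), rose bengal (cat.), MeOH/CH2Cl2, −78 °C; then NaBH4, 0 °C; then aq. citric acid (pH 4)
Reagents that add atoms: oxygen O=O
Why: Singlet oxygen adds [4+2] across the electron-rich silylfuran much faster than it reacts with the 1,1-disubstituted C8=C17 alkene, the silyl group migrates to oxygen in the endoperoxide so that its carbon (C16, next to C13) becomes the lactone carbonyl of the γ-hydroxybutenolide 17, and NaBH4 then reduces the masked C15 aldehyde so that mild acid closes the 16,15-lactone with C12 untouched.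

Step 11
Reactants: 18 (3R,4S,5S,9R,10S,12R)-12-hydroxy-18-(tert-butyldimethylsilyloxy)-3-(triethylsilyloxy)labda-8(17),13-dien-16,15-olide
Product: 19 (3R,4S,5S,9R,10S,12R)-3,12,18-trihydroxylabda-8(17),13-dien-16,15-olide (CNP0270153.3)
Conditions: HF·pyridine, pyridine, THF, 0 °C to rt
Reagents that add atoms: none
Why: Fluoride cleaves both silyl ethers under buffered, weakly acidic conditions that should avoid protonation of C8=C17 (and hence ether formation with the C12 hydroxyl) and base-induced damage to the butenolide.

**Compound list**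

1 | (2E,6E)-farnesyl acetate [(2E,6E)-3,7,11-trimethyldodeca-2,6,10-trien-1-yl acetate] | CC(C)=CCC/C(C)=C/CC/C(C)=C/COC(C)=O | starting material
2 | (2E,6E,10E)-12-hydroxyfarnesyl acetate | OC/C(C)=C/CC/C(C)=C/CC/C(C)=C/COC(C)=O | intermediate
3 | (10R,11R)-10,11-epoxy-12-hydroxyfarnesyl acetate [(2E,6E)-9-[(2R,3R)-3-(hydroxymethyl)-3-methyloxiran-2-yl]-3,7-dimethylnona-2,6-dien-1-yl acetate; CH2OH trans to the chain] | OC[C@@]1(C)O[C@@H]1CC/C(C)=C/CC/C(C)=C/COC(C)=O | intermediate
4 | tert-butyldimethylsilyl ether of 3 | CC(C)(C)[Si](C)(C)OC[C@@]1(C)O[C@@H]1CC/C(C)=C/CC/C(C)=C/COC(C)=O | intermediate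
5 | (3R,4S,5S,9R,10R)-18-(tert-butyldimethylsilyloxy)-3-hydroxy-12,13,14,15,16-pentanorlabd-8(17)-en-11-yl acetate (trans-decalin; 3-OH equatorial; C4 with equatorial CH2OTBS and axial CH3 cis to C20; H5 and H9 trans to C20; exocyclic C8=C17) | C=C1CC[C@@H]2[C@@](C)(CO[Si](C)(C)C(C)(C)C)[C@H](O)CC[C@@]2(C)[C@@H]1COC(C)=O | intermediate
6 | 3-O-triethylsilyl ether of 5 | C=C1CC[C@@H]2[C@@](C)(CO[Si](C)(C)C(C)(C)C)[C@H](O[Si](CC)(CC)CC)CC[C@@]2(C)[C@@H]1COC(C)=O | intermediate
7 | (3R,4S,5S,9R,10R)-18-(tert-butyldimethylsilyloxy)-3-(triethylsilyloxy)-12,13,14,15,16-pentanorlabd-8(17)-en-11-ol | C=C1CC[C@@H]2[C@@](C)(CO[Si](C)(C)C(C)(C)C)[C@H](O[Si](CC)(CC)CC)CC[C@@]2(C)[C@@H]1CO | intermediate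
8 | (3R,4S,5S,9R,10R)-11-iodo-18-(tert-butyldimethylsilyloxy)-3-(triethylsilyloxy)-12,13,14,15,16-pentanorlabd-8(17)-ene | C=C1CC[C@@H]2[C@@](C)(CO[Si](C)(C)C(C)(C)C)[C@H](O[Si](CC)(CC)CC)CC[C@@]2(C)[C@@H]1CI | intermediate
9 | furan-3-carbaldehyde | O=Cc1ccoc1 | starting material
10 | lithium α-amino alkoxide from 9 and lithium N,N,N'-trimethylethylenediamide (not isolated) | [Li]OC(c1ccoc1)N(C)CCN(C)C | intermediate
11 | furan C2-lithio derivative of 10 (not isolated) | [Li]OC(c1ccoc1[Li])N(C)CCN(C)C | intermediate
12 | furan C2-trimethylsilyl derivative of 10 (not isolated) | [Li]OC(c1ccoc1[Si](C)(C)C)N(C)CCN(C)C | intermediate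
13 | 2-(trimethylsilyl)furan-3-carbaldehyde | O=Cc1ccoc1[Si](C)(C)C | intermediate
14 | C11 alkylzinc iodide from 8 (not isolated) | C=C1CC[C@@H]2[C@@](C)(CO[Si](C)(C)C(C)(C)C)[C@H](O[Si](CC)(CC)CC)CC[C@@]2(C)[C@@H]1C[Zn]I | intermediate
15 | C11 alkyl(trimethylsilylmethyl)zinc (not isolated) | C=C1CC[C@@H]2[C@@](C)(CO[Si](C)(C)C(C)(C)C)[C@H](O[Si](CC)(CC)CC)CC[C@@]2(C)[C@@H]1C[Zn]C[Si](C)(C)C | intermediate
16 | (3R,4S,5S,9R,10S,12R)-15,16-epoxy-18-(tert-butyldimethylsilyloxy)-3-(triethylsilyloxy)-16-(trimethylsilyl)labda-8(17),13(16),14-trien-12-ol (2-silyl-3-furyl carbinol) | C=C1CC[C@@H]2[C@@](C)(CO[Si](C)(C)C(C)(C)C)[C@H](O[Si](CC)(CC)CC)CC[C@@]2(C)[C@@H]1C[C@@H](O)c1ccoc1[Si](C)(C)C | intermediate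
17 | (12R)-12,15-dihydroxy-18-(tert-butyldimethylsilyloxy)-3-(triethylsilyloxy)labda-8(17),13-dien-16,15-olide (γ-hydroxybutenolide, C15 epimers, not isolated) | C=C1CC[C@@H]2[C@@](C)(CO[Si](C)(C)C(C)(C)C)[C@H](O[Si](CC)(CC)CC)CC[C@@]2(C)[C@@H]1C[C@@H](O)C1=CC(O)OC1=O | intermediate
18 | (3R,4S,5S,9R,10S,12R)-12-hydroxy-18-(tert-butyldimethylsilyloxy)-3-(triethylsilyloxy)labda-8(17),13-dien-16,15-olide | C=C1CC[C@@H]2[C@@](C)(CO[Si](C)(C)C(C)(C)C)[C@H](O[Si](CC)(CC)CC)CC[C@@]2(C)[C@@H]1C[C@@H](O)C1=CCOC1=O | intermediate
19 | (3R,4S,5S,9R,10S,12R)-3,12,18-trihydroxylabda-8(17),13-dien-16,15-olide (CNP0270153.3) | C=C1CC[C@@H]2[C@@](C)(CO)[C@H](O)CC[C@@]2(C)[C@@H]1C[C@@H](O)C1=CCOC1=O | target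

**Step count.** Total: 11 steps. Longest linear sequence: 10 steps (steps 1–7 and 9–11, from (2E,6E)-farnesyl acetate); step 8 is the one-step side branch.

**Steps most likely to fail**

Step 9 (key step). What may go wrong: slow transfer of the β-branched decalin alkyl group from zinc to titanium, so that β-hydride reduction of aldehyde 13 or transfer of the silylmethyl group competes, and erosion of facial control by uncatalysed background addition. Fallback (bond formation and stereocontrol separated): starting from iodide 8, iodine–lithium exchange (t-BuLi, Et2O/pentane, −78 °C) and unselective addition to 13 would give the C12-epimeric carbinol mixture F1. Dess–Martin oxidation would give the heteroaryl ketone F2. Corey–Bakshi–Shibata reduction with the (S)-methyl oxazaborolidine and BH3·SMe2 (the heteroaryl ring as the large group) should then set 12R by reagent control and return to the route at 16.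

Step 4. What may go wrong: insufficient discrimination between the two faces of the planar C4 radical (C4 epimers), reduction of a radical by Cp2TiCl before ring closure with β-elimination of the silyloxy group, and escape of the C8 radical to endocyclic alkene isomers. Fallback (cationic, stereospecific closure): from 4, MeAlCl2 in CH2Cl2 at −78 °C should open the oxirane with inversion at C4 in concert with anti addition across both E alkenes, so that the E-CH2OTBS group must end equatorial. The C8 cation is captured by the neighbouring C11 acetate as a dioxanylium ion and released on aqueous work-up as the 8-hydroxy 11-acetate F3. TESCl/imidazole would silylate only the secondary O3 to give the 3-O-triethylsilyl ether F4. SOCl2/pyridine at −78 °C should then dehydrate the equatorial tertiary alcohol, which has no antiperiplanar ring hydrogen, towards the exocyclic alkene, rejoining the route at 6.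

Step 10. What may go wrong: ene reaction of singlet oxygen at C8=C17, loss of the C16 silyl group before cycloaddition (loss of regiocontrol), and conjugate reduction of the butenolide or incomplete reduction of the lactol by NaBH4. Fallback (electrophilic oxidation without lactol or hydride): from 16, buffered peracetic acid (AcOOH, NaOAc, CH2Cl2, 0 °C) should oxidise the silylated C16=C13 bond of the furan, the silyl group shifting from carbon to oxygen to give the 2-(trimethylsilyloxy)furan F5. Protodesilylation of F5 with protonation at C15 (Et3N to complete conjugation) should give butenolide 18 directly.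

**Further compounds**

F1 | step 9 | C12-epimeric mixture of 16 (12R and 12S carbinols) | C=C1CC[C@@H]2[C@@](C)(CO[Si](C)(C)C(C)(C)C)[C@H](O[Si](CC)(CC)CC)CC[C@@]2(C)[C@@H]1CC(O)c1ccoc1[Si](C)(C)C
F2 | step 9 | (3R,4S,5S,9R,10S)-15,16-epoxy-18-(tert-butyldimethylsilyloxy)-3-(triethylsilyloxy)-16-(trimethylsilyl)labda-8(17),13(16),14-trien-12-one | C=C1CC[C@@H]2[C@@](C)(CO[Si](C)(C)C(C)(C)C)[C@H](O[Si](CC)(CC)CC)CC[C@@]2(C)[C@@H]1CC(=O)c1ccoc1[Si](C)(C)C
F3 | step 4 | 18-(tert-butyldimethylsilyloxy)-3,8-dihydroxy-12,13,14,15,16-pentanorlabdan-11-yl acetate (8-OH equatorial, C17 methyl axial, other centres as in 5) | C[C@]1(O)CC[C@@H]2[C@@](C)(CO[Si](C)(C)C(C)(C)C)[C@H](O)CC[C@@]2(C)[C@@H]1COC(C)=O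
F4 | step 4 | 3-O-triethylsilyl ether of F3 | C[C@]1(O)CC[C@@H]2[C@@](C)(CO[Si](C)(C)C(C)(C)C)[C@H](O[Si](CC)(CC)CC)CC[C@@]2(C)[C@@H]1COC(C)=O
F5 | step 10 | (12R)-15,16-epoxy-18-(tert-butyldimethylsilyloxy)-3-(triethylsilyloxy)-16-(trimethylsilyloxy)labda-8(17),13(16),14-trien-12-ol | C=C1CC[C@@H]2[C@@](C)(CO[Si](C)(C)C(C)(C)C)[C@H](O[Si](CC)(CC)CC)CC[C@@]2(C)[C@@H]1C[C@@H](O)c1ccoc1O[Si](C)(C)C
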